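**Assumption (one line):** the cyclohexene is numbered as in the SMILES (C1 methyl-bearing, C2 =CH, C3 aryl, C4 aroyl, C5 resorcinyl, C6 CH2), which makes the target (3S,4R,5S), i.e. 3,4-cis/4,5-trans (the endo adduct); the flavoprotein MaDA (Diels–Alderase of Morus alba) is not sold, is obtained by heterologous expression, and is treated as a catalyst, not a starting material.

## Retrosynthetic overview

- The cyclohexene is the only ring to build. It is cut at C3–C4 and C5–C6 into a dehydroprenyl chalcone (diene) and a 2'-hydroxychalcone (dienophile), joined in the last step by an enzyme-catalysed endo [4+2] on the fully unprotected polyphenols, which sets all three stereocenters at once.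
- Each chalcone comes from a Suzuki–Miyaura coupling of an unprotected 3'-iodochalcone with a C5 (E)-alkenyl pinacolboronate, itself made from a C5 alkyne and pinacolborane.
- Both iodochalcones come from acid-mediated Claisen–Schmidt condensation of one common ketone, 3-iodo-2,4-dihydroxyacetophenone, with 4-hydroxybenzaldehyde or 2,4-dihydroxybenzaldehyde.
- The common ketone comes from iodination of 2,4-dihydroxyacetophenone.
- Ring order: all aromatic rings are bought; the cyclohexene is formed last.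

## Route

Step 1
Reactants: 1 2,4-dihydroxyacetophenone
Product: 2 1-(2,4-dihydroxy-3-iodophenyl)ethanone
Conditions: I2 (0.4 equiv), HIO3 (0.2 equiv), EtOH/H2O, 35 °C
Reagents that add atoms: iodine, II; iodic acid, OI(=O)=O
Why: Electrophilic aromatic iodination in which the carbon between the two hydroxyls of the chelated ketone is the most nucleophilic site; the minor 5-iodo isomer is removed by crystallisation (the 3-iodo isomer shows two ortho-coupled doublets in the 1H NMR) and no stereocenter is formed.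

Step 2
Reactants: 2 1-(2,4-dihydroxy-3-iodophenyl)ethanone; 3 2,4-dihydroxybenzaldehyde
Product: 5 (E)-1-(2,4-dihydroxy-3-iodophenyl)-3-(2,4-dihydroxyphenyl)prop-2-en-1-one, via flavylium chloride 4 (not isolated)
Conditions: HCl (4 M in 1,4-dioxane, 5 equiv), EtOAc, rt, 24 h; then 1 M aq NaOH/MeOH (pH 12), rt, dark, 2 h; then AcOH to pH 5
Reagents that add atoms: sodium hydroxide (aqueous), [Na+].[OH-] (its oxygen ends as the ketone oxygen of 5)
Why: Acid-mediated Claisen–Schmidt (aldol) condensation in which the ortho-hydroxyl of the aldehyde ring closes on the ketone to give the flavylium salt 4 (the classical flavylium synthesis), followed by the known flavylium-to-chalcone ring opening (hydroxide adds at C2, the hemiketal opens, and the chalcone settles as the thermodynamically favoured E isomer); no stereocenter is formed.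

Step 3
Reactants: 6 3-methylbut-1-yne
Product: 7 (E)-4,4,5,5-tetramethyl-2-(3-methylbut-1-enyl)-1,3,2-dioxaborolane
Conditions: HBpin (1.05 equiv), Cp2Zr(H)Cl (5 mol%), Et3N (10 mol%), neat, sealed tube, 60 °C
Reagents that add atoms: pinacolborane, CC1(C)OBOC1(C)C
Why: Cp2Zr(H)Cl-catalysed hydroboration of a terminal alkyne with pinacolborane is a syn, anti-Markovnikov addition and gives only the (E)-alkenylboronate; no stereocenter.

Step 4
Reactants: 5 (E)-1-(2,4-dihydroxy-3-iodophenyl)-3-(2,4-dihydroxyphenyl)prop-2-en-1-one; 7 (E)-4,4,5,5-tetramethyl-2-(3-methylbut-1-enyl)-1,3,2-dioxaborolane (1.5 equiv)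
Product: 8 (E)-1-[2,4-dihydroxy-3-((E)-3-methylbut-1-enyl)phenyl]-3-(2,4-dihydroxyphenyl)prop-2-en-1-one
Conditions: Pd(OAc)2 (5 mol%), SPhos (10 mol%), K2CO3 (6 equiv), 1,4-dioxane/H2O 4:1 (degassed), 60 °C
Reagents that add atoms: none
Why: Suzuki–Miyaura cross-coupling, in which aryl iodides couple in aqueous base with free phenols present (as phenoxides), the electron-rich biarylphosphine copes with the flanked, electron-rich iodide, and the (E)-geometry of 7 is retained; no stereocenter.

Step 5
Reactants: 2 1-(2,4-dihydroxy-3-iodophenyl)ethanone; 9 4-hydroxybenzaldehyde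
Product: 10 (E)-1-(2,4-dihydroxy-3-iodophenyl)-3-(4-hydroxyphenyl)prop-2-en-1-one
Conditions: HCl (4 M in 1,4-dioxane, 3 equiv), EtOH, rt, 24 h
Reagents that add atoms: none
Why: Acid-catalysed Claisen–Schmidt (aldol) condensation, which tolerates free phenols because no deactivated phenoxide aldehyde is formed; this aldehyde has no ortho-hydroxyl, so the (E)-chalcone forms directly; no stereocenter.

Step 6
Reactants: 11 2-methylbut-1-en-3-yne
Product: 12 (E)-4,4,5,5-tetramethyl-2-(3-methylbuta-1,3-dienyl)-1,3,2-dioxaborolane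
Conditions: HBpin (1.05 equiv), Cp2Zr(H)Cl (5 mol%), Et3N (10 mol%), neat, sealed tube, 60 °C
Reagents that add atoms: pinacolborane, CC1(C)OBOC1(C)C
Why: The same syn hydroboration, chemoselective for the terminal alkyne over the 1,1-disubstituted alkene, gives the (E)-dienylboronate; no stereocenter.

Step 7
Reactants: 10 (E)-1-(2,4-dihydroxy-3-iodophenyl)-3-(4-hydroxyphenyl)prop-2-en-1-one; 12 (E)-4,4,5,5-tetramethyl-2-(3-methylbuta-1,3-dienyl)-1,3,2-dioxaborolane (1.5 equiv)
Product: 13 (E)-1-[2,4-dihydroxy-3-((E)-3-methylbuta-1,3-dienyl)phenyl]-3-(4-hydroxyphenyl)prop-2-en-1-one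
Conditions: Pd(OAc)2 (5 mol%), SPhos (10 mol%), K2CO3 (5 equiv), 1,4-dioxane/H2O 4:1 (degassed), 50 °C, dark; cold work-up at pH 6, used at once
Reagents that add atoms: none
Why: Suzuki–Miyaura cross-coupling as in step 4 with retention of the diene geometry; the free-phenol diene is kept cold, dark and dilute because ortho-hydroxyaryl dienes drift to 2,2-dimethylchromenes; no stereocenter.

Step 8
Reactants: 13 (E)-1-[2,4-dihydroxy-3-((E)-3-methylbuta-1,3-dienyl)phenyl]-3-(4-hydroxyphenyl)prop-2-en-1-one (1.3 equiv, added in portions); 8 (E)-1-[2,4-dihydroxy-3-((E)-3-methylbut-1-enyl)phenyl]-3-(2,4-dihydroxyphenyl)prop-2-en-1-one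
Product: 14 (E)-1-{3-[(1S,5S,6R)-6-{2,4-dihydroxy-3-[(E)-3-methylbut-1-enyl]benzoyl}-5-(2,4-dihydroxyphenyl)-3-methylcyclohex-2-en-1-yl]-2,4-dihydroxyphenyl}-3-(4-hydroxyphenyl)prop-2-en-1-one (CNP0140882.1)
Conditions: recombinant Morus alba Diels–Alderase MaDA (FAD-containing protein, about 0.2 mol%), Tris·HCl buffer (50 mM, pH 8.0)/DMSO 19:1, 37 °C, dark, argon
Reagents that add atoms: none
Why: Enzyme-catalysed intermolecular Diels–Alder reaction ([4+2]) by the enzyme that builds the endo mulberry adducts from these two substrate classes: it holds the 2'-hydroxychalcone 8 and the diene 13 in the endo transition state (C3–C4 cis, with C4–C5 trans carried over from the (E)-enone) on one pair of faces, so C3, C4 and C5 are set together as 3S,4R,5S, and the diene CH2 bonds to the enone β-carbon as the electronically matched regiochemistry.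

## Compound list

1 | 2,4-dihydroxyacetophenone | CC(=O)c1ccc(O)cc1O | starting material
2 | 1-(2,4-dihydroxy-3-iodophenyl)ethanone | CC(=O)c1ccc(O)c(I)c1O | intermediate
3 | 2,4-dihydroxybenzaldehyde | O=Cc1ccc(O)cc1O | starting material
4 | 2-(2,4-dihydroxy-3-iodophenyl)-7-hydroxychromenylium chloride (flavylium chloride) | Oc1ccc2ccc(-c3ccc(O)c(I)c3O)[o+]c2c1.[Cl-] | intermediate
5 | (E)-1-(2,4-dihydroxy-3-iodophenyl)-3-(2,4-dihydroxyphenyl)prop-2-en-1-one | O=C(/C=C/c1ccc(O)cc1O)c1ccc(O)c(I)c1O | intermediate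
6 | 3-methylbut-1-yne | CC(C)C#C | starting material
7 | (E)-4,4,5,5-tetramethyl-2-(3-methylbut-1-enyl)-1,3,2-dioxaborolane | CC(C)/C=C/B1OC(C)(C)C(C)(C)O1 | intermediate
8 | (E)-1-[2,4-dihydroxy-3-((E)-3-methylbut-1-enyl)phenyl]-3-(2,4-dihydroxyphenyl)prop-2-en-1-one | CC(C)/C=C/c1c(O)ccc(C(=O)/C=C/c2ccc(O)cc2O)c1O | intermediate
9 | 4-hydroxybenzaldehyde | O=Cc1ccc(O)cc1 | starting material
10 | (E)-1-(2,4-dihydroxy-3-iodophenyl)-3-(4-hydroxyphenyl)prop-2-en-1-one | O=C(/C=C/c1ccc(O)cc1)c1ccc(O)c(I)c1O | intermediate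
11 | 2-methylbut-1-en-3-yne | CC(=C)C#C | starting material
12 | (E)-4,4,5,5-tetramethyl-2-(3-methylbuta-1,3-dienyl)-1,3,2-dioxaborolane | CC(=C)/C=C/B1OC(C)(C)C(C)(C)O1 | intermediate
13 | (E)-1-[2,4-dihydroxy-3-((E)-3-methylbuta-1,3-dienyl)phenyl]-3-(4-hydroxyphenyl)prop-2-en-1-one | CC(=C)/C=C/c1c(O)ccc(C(=O)/C=C/c2ccc(O)cc2)c1O | intermediate
14 | (E)-1-{3-[(1S,5S,6R)-6-{2,4-dihydroxy-3-[(E)-3-methylbut-1-enyl]benzoyl}-5-(2,4-dihydroxyphenyl)-3-methylcyclohex-2-en-1-yl]-2,4-dihydroxyphenyl}-3-(4-hydroxyphenyl)prop-2-en-1-one | CC1=C[C@H](c2c(O)ccc(C(=O)/C=C/c3ccc(O)cc3)c2O)[C@H](C(=O)c2ccc(O)c(/C=C/C(C)C)c2O)[C@@H](c2ccc(O)cc2O)C1 | target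

## Step count and risks

Total steps: 8. Longest linear sequence: 4 steps (1 → 2 → 5 → 8 → 14 through steps 1, 2, 4, 8, or 1 → 2 → 10 → 13 → 14 through steps 1, 5, 7, 8).

**Step 8 (most likely to fail).** The enzyme may refuse a dienophile whose C5 side chain is conjugated to the ring instead of being a prenyl group, or may use 13 as a dienophile as well. The fallback sets out from 13 and 8 and comes back at 14; it replaces the enzyme by a chiral borate-templated Diels–Alder reaction on acetates. Compound 13 is acetylated at all three hydroxyls (Ac2O, DMAP, pyridine) to the diene triacetate (E)-1-[2,4-diacetoxy-3-((E)-3-methylbuta-1,3-dienyl)phenyl]-3-(4-acetoxyphenyl)prop-2-en-1-one F1. Compound 8 is acetylated only at its three non-chelated hydroxyls (Ac2O 3.1 equiv, Et3N, CH2Cl2, 0 °C) to the 2'-hydroxychalcone triacetate (E)-1-[4-acetoxy-2-hydroxy-3-((E)-3-methylbut-1-enyl)phenyl]-3-(2,4-diacetoxyphenyl)prop-2-en-1-one F2. The borate made from BH3·THF, AcOH and one antipode of VANOL (2.5 equiv each, THF) binds F2 through its free 2'-hydroxyl and carbonyl and adds F1; after chromatographic removal of the exo isomer this gives the endo adduct hexaacetate F3. K2CO3 in MeOH at 0 °C then removes the six acetates to give 14. The VANOL antipode used is the one that delivers the (3S,4R,5S) series, checked by CD on F3.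

**Step 2.** The iodide between two hydroxyls may be lost in strong acid, or the flavylium ring opening may stall or continue to the flavanone. The fallback sets out from 2 and 3 and comes back at 5; it replaces the acid/flavylium path by a base-mediated condensation of protected partners. Compound 2 is protected at its non-chelated hydroxyl (MOMCl, K2CO3, acetone) as 1-[2-hydroxy-3-iodo-4-(methoxymethoxy)phenyl]ethanone F4, and 3 at both hydroxyls (MOMCl, iPr2NEt, CH2Cl2) as 2,4-bis(methoxymethoxy)benzaldehyde F5. KOH in EtOH/H2O at rt joins them to the tris-MOM iodochalcone (E)-1-[2-hydroxy-3-iodo-4-(methoxymethoxy)phenyl]-3-[2,4-bis(methoxymethoxy)phenyl]prop-2-en-1-one F6. HCl in MeOH at 40 °C removes the three acetals to give 5; this is safe because no acid-sensitive alkene is present yet and the trans-chalcone is kinetically stable to brief acid.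

**Step 7.** The free-phenol diene 13 may cyclise to a chromene or oligomerise under warm aqueous base. The fallback sets out from 10 (with 12) and comes back at 13; it carries the diene through the coupling in masked, storable form. Compound 10 is silylated at its two non-chelated hydroxyls (TBSCl, imidazole, DMF) to the bis-silyl iodochalcone (E)-1-[4-(tert-butyldimethylsilyloxy)-2-hydroxy-3-iodophenyl]-3-[4-(tert-butyldimethylsilyloxy)phenyl]prop-2-en-1-one F7. An anhydrous Suzuki–Miyaura coupling with 12 (Pd(OAc)2, SPhos, powdered K3PO4, toluene, 60 °C) gives the bis-silyl diene chalcone (E)-1-[4-(tert-butyldimethylsilyloxy)-2-hydroxy-3-((E)-3-methylbuta-1,3-dienyl)phenyl]-3-[4-(tert-butyldimethylsilyloxy)phenyl]prop-2-en-1-one F8. Bu4NF/AcOH in THF at 0 °C releases 13 just before step 8.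

Further compounds
F1 | step 8 | (E)-1-[2,4-diacetoxy-3-((E)-3-methylbuta-1,3-dienyl)phenyl]-3-(4-acetoxyphenyl)prop-2-en-1-one | CC(=C)/C=C/c1c(OC(C)=O)ccc(C(=O)/C=C/c2ccc(OC(C)=O)cc2)c1OC(C)=O
F2 | step 8 | (E)-1-[4-acetoxy-2-hydroxy-3-((E)-3-methylbut-1-enyl)phenyl]-3-(2,4-diacetoxyphenyl)prop-2-en-1-one | CC(C)/C=C/c1c(OC(C)=O)ccc(C(=O)/C=C/c2ccc(OC(C)=O)cc2OC(C)=O)c1O
F3 | step 8 | hexaacetate of 14 (3S,4R,5S; only the chelated hydroxyl of the aroyl ring free) | CC1=C[C@H](c2c(OC(C)=O)ccc(C(=O)/C=C/c3ccc(OC(C)=O)cc3)c2OC(C)=O)[C@H](C(=O)c2ccc(OC(C)=O)c(/C=C/C(C)C)c2O)[C@@H](c2ccc(OC(C)=O)cc2OC(C)=O)C1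
F4 | step 2 | 1-[2-hydroxy-3-iodo-4-(methoxymethoxy)phenyl]ethanone | CC(=O)c1ccc(OCOC)c(I)c1O
F5 | step 2 | 2,4-bis(methoxymethoxy)benzaldehyde | COCOc1ccc(C=O)c(OCOC)c1
F6 | step 2 | (E)-1-[2-hydroxy-3-iodo-4-(methoxymethoxy)phenyl]-3-[2,4-bis(methoxymethoxy)phenyl]prop-2-en-1-one | O=C(/C=C/c1ccc(OCOC)cc1OCOC)c1ccc(OCOC)c(I)c1O
F7 | step 7 | (E)-1-[4-(tert-butyldimethylsilyloxy)-2-hydroxy-3-iodophenyl]-3-[4-(tert-butyldimethylsilyloxy)phenyl]prop-2-en-1-one | O=C(/C=C/c1ccc(O[Si](C)(C)C(C)(C)C)cc1)c1ccc(O[Si](C)(C)C(C)(C)C)c(I)c1O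
F8 | step 7 | (E)-1-[4-(tert-butyldimethylsilyloxy)-2-hydroxy-3-((E)-3-methylbuta-1,3-dienyl)phenyl]-3-[4-(tert-butyldimethylsilyloxy)phenyl]prop-2-en-1-one | CC(=C)/C=C/c1c(O[Si](C)(C)C(C)(C)C)ccc(C(=O)/C=C/c2ccc(O[Si](C)(C)C(C)(C)C)cc2)c1O
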